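**Retrosynthetic overview**
1. The (E)-enol ester is made last by Wittig reaction of a C10 aldehyde with an acyloxymethylene ylide. One ozonolysis unmasks both the aldehyde (from vinyl) and the acetonyl group (from 2-methylallyl).
2. Vinyl is added to C10 of a 5-(2-methylallyl) enone from the exo face and C5 is then protonated from the exo face. The 2-methylallyl group enters by Stille coupling of an α-bromo enone.
3. The seven-membered ring comes from one-carbon ring expansion (dibromocarbene) of a bicyclo[3.3.1]nonan-3-one. The pyran comes from dehydrative etherification C15–O–C18.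
4. Key step: radical 6-exo cyclisation of a bromohydrin-derived C14 radical onto a Baylis–Hillman cyclohexenone with O2 capture at C3. It forms C2–C14 and sets C2, C3 and C14.
5. C11 is set by copper-catalysed asymmetric conjugate addition. Ring order: purchased cyclohexenone ring → cyclohexane (radical) → pyran → seven-membered ring.

Convention and assumption: bridged compounds carry vibsane locants (C1 CH2 bridge, C2 ring-fusion CH, C3 carbinol, C4 C=O, C5 the carbon next to C4, C10, C11 quaternary C–CH3, C12–C13, C14, C15 = CMe2, C18 = CH2O); "exo" is the face of the keto bridge turned away from C12–C14; the ligand antipode giving (R) in step 1 is assumed available.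

**Step 1**
Reactants: 1 3-methylcyclohex-2-en-1-one; 2 5-bromo-2-methylpent-2-ene
Product: 4 (R)-3-methyl-3-(4-methylpent-3-en-1-yl)cyclohexan-1-one, via homoprenylmagnesium bromide 3 (not isolated)
Conditions: 2, Mg, Et2O, rt; then added to 1, Cu(OTf)2 (3 mol %), C2-symmetric chiral imidazolinium NHC precursor (4 mol %), Et2O, 0 °C; 1 M HCl
Reagents that add atoms: none
Why: Copper-catalysed asymmetric conjugate addition of a Grignard reagent to a β-methyl enone (Alexakis type), in which the chiral NHC–copper complex selects the enone face and sets the quaternary C11 as R (about 90 % ee expected, to be raised by recrystallising the triol of step 5).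

**Step 2**
Reactants: 4 (R)-3-methyl-3-(4-methylpent-3-en-1-yl)cyclohexan-1-one
Product: 5 (S)-5-methyl-5-(4-methylpent-3-en-1-yl)cyclohex-2-en-1-one
Conditions: 2-iodoxybenzoic acid (IBX, 2.5 equiv), DMSO/PhF, 70 °C
Reagents that add atoms: none
Why: Nicolaou IBX dehydrogenation, in which only the α-carbon remote from the quaternary centre has β-hydrogens, so a single enone forms and the stereocentre is untouched (the descriptor changes to S only by CIP priority).

**Step 3**
Reactants: 5 (S)-5-methyl-5-(4-methylpent-3-en-1-yl)cyclohex-2-en-1-one; 6 formaldehyde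
Product: 7 (S)-2-(hydroxymethyl)-5-methyl-5-(4-methylpent-3-en-1-yl)cyclohex-2-en-1-one
Conditions: 6 (37 % aq.), DMAP (20 mol %), THF/H2O, rt
Reagents that add atoms: none
Why: Morita–Baylis–Hillman hydroxymethylation, in which DMAP adds conjugately, the enolate traps formaldehyde and DMAP is expelled, placing C18 on the enone α-carbon.

**Step 4**
Reactants: 7 (S)-2-(hydroxymethyl)-5-methyl-5-(4-methylpent-3-en-1-yl)cyclohex-2-en-1-one
Product: 8 (5S)-5-(3-bromo-4-hydroxy-4-methylpentyl)-2-(hydroxymethyl)-5-methylcyclohex-2-en-1-one (both CHBr epimers)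
Conditions: NBS (1.05 equiv), THF/H2O 4:1, 0 °C
Reagents that add atoms: N-bromosuccinimide O=C1CCC(=O)N1Br; water O
Why: Bromohydrin formation, in which the electron-rich trisubstituted alkene (not the enone) forms the bromonium ion and water opens it at the tertiary carbon (Markovnikov), giving the secondary bromide radical precursor whose CHBr centre is erased in step 5.

**Step 5**
Reactants: 8 (5S)-5-(3-bromo-4-hydroxy-4-methylpentyl)-2-(hydroxymethyl)-5-methylcyclohex-2-en-1-one
Product: 10 (1S,2R,5S,8R)-2-hydroxy-2-(hydroxymethyl)-8-(2-hydroxypropan-2-yl)-5-methylbicyclo[3.3.1]nonan-3-one, via tertiary hydroperoxide 9 (not isolated)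
Conditions: Bu3SnH (1.3 equiv) + AIBN (0.2 equiv) by syringe pump over 6 h, PhMe (0.01 M), 80 °C, slow stream of N2 containing ca. 0.2 vol % O2; then PPh3, rt
Reagents that add atoms: dioxygen O=O
Why: Proposed new method: Bu3Sn• abstracts bromine, the β-hydroxy C14 radical closes 6-exo-trig onto the enone β-carbon (chair transition state, CMe2OH equatorial, chain necessarily cis-bridging) faster than it meets O2 at this very low O2 level, and the resulting tertiary α-keto radical, which has no fast alternative at low Bu3SnH concentration, is captured by O2 on the open exo face (C3–O exo, CH2OH endo) to give hydroperoxide 9 that PPh3 reduces, the closest known type being the tin hydride/O2 radical cyclisation–hydroxylation (Giese cyclisation followed by aerobic trapping).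

**Step 6**
Reactants: 10 (1S,2R,5S,8R)-2-hydroxy-2-(hydroxymethyl)-8-(2-hydroxypropan-2-yl)-5-methylbicyclo[3.3.1]nonan-3-one
Product: 11 (2S,3R,11S,14R) C5-nor tricyclic ketol (the bicyclo[3.3.1]nonan-3-one of 10 with C15–O–C18 closed as a cis-fused 2,2-dimethyltetrahydropyran, C3–OH exo)
Conditions: TsOH·H2O (10 mol %), CH2Cl2, 0 °C to rt
Reagents that add atoms: none
Why: Acid-catalysed dehydrative cycloetherification (SN1), in which the tertiary C15 carbinol ionises and is captured by the neighbouring equatorial CH2OH held syn to it by the bicycle, with no change at any stereocentre.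

**Step 7**
Reactants: 11 (2S,3R,11S,14R) C5-nor tricyclic ketol
Product: 12 bis-silyl derivative of 11 (C4(OSiMe3)=C10 silyl enol ether, C3–OSiMe3)
Conditions: Me3SiOTf (2.5 equiv), Et3N, CH2Cl2, 0 °C
Reagents that add atoms: trimethylsilyl triflate C[Si](C)(C)OS(=O)(=O)C(F)(F)F
Why: Soft enolisation/silylation, in which C3 is quaternary so the silyl enol ether can form only toward C10 and the tertiary hydroxyl is capped at the same time.

**Step 8**
Reactants: 12 bis-silyl derivative of 11; 13 bromoform
Product: 15 (2S,3R,11S,14R)-5-bromo-3-(trimethylsilyloxy) tricyclic C5(10)-en-4-one (seven-membered α-bromo enone, pyran as in 11), via dibromocyclopropane 14 (not isolated)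
Conditions: 13, KOt-Bu, pentane, −20 °C to rt; then PhMe, K2CO3, 80 °C
Reagents that add atoms: none
Why: Dibromocarbene cyclopropanation of the silyl enol ether followed by thermal electrocyclic opening of the siloxy-dibromocyclopropane (loss of Me3SiBr) inserts C5 between C4 and C10 and gives the α-bromo enone regiospecifically.

**Step 9**
Reactants: 15 α-bromo enone; 16 (2-methylallyl)magnesium chloride
Product: 18 (2S,3R,11S,14R)-5-(2-methylallyl)-3-(trimethylsilyloxy) tricyclic C5(10)-en-4-one, via tributyl(2-methylallyl)stannane 17 (not isolated)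
Conditions: 16, Bu3SnCl (1.05 equiv), THF, 0 °C to rt; then 15, Pd2(dba)3 (2.5 mol %), AsPh3, CuI, DMF, 60 °C
Reagents that add atoms: none
Why: Migita–Kosugi–Stille coupling of the α-bromo enone with the allylstannane made in the flask (unlike the Grignard reagent it does not add to ketones) places the acetonyl precursor on C5 before C10 is functionalised.

**Step 10**
Reactants: 18 5-(2-methylallyl) enone; 19 vinylmagnesium bromide
Product: 21 (2S,3R,5S,10S,11S,14R)-3-hydroxy-5-(2-methylallyl)-10-vinyl tricyclic 4-ketone, via bis-silyl enol ether 20 (not isolated)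
Conditions: 19 (3 equiv), CuBr·SMe2 (20 mol %), Me3SiCl, HMPA, THF, −78 to −40 °C; then 1 M HCl, THF, 0 °C
Reagents that add atoms: none
Why: Copper-catalysed, Me3SiCl-accelerated conjugate addition (Kuwajima–Nakamura conditions) delivers vinyl to C10 on the exo face away from the C12–C14 bridge, and protonolysis of the silyl enol ether likewise puts H on the exo face of C5, so the 2-methylallyl group ends endo and trans to vinyl as the target requires.

**Step 11**
Reactants: 21 3-hydroxy-5-(2-methylallyl)-10-vinyl tricyclic 4-ketone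
Product: 23 (2S,3R,5S,10S,11S,14R)-3-hydroxy-4-oxo-5-(2-oxopropyl) tricyclic 10-carbaldehyde, via bis-ozonide 22 (not isolated)
Conditions: O3, CH2Cl2, −78 °C; then Me2S, −78 °C to rt
Reagents that add atoms: ozone [O-][O+]=O
Why: Ozonolysis with reductive work-up cleaves both terminal alkenes at once, turning 2-methylallyl into the acetonyl group and vinyl into the C10 aldehyde without touching a stereocentre.

**Step 12**
Reactants: 24 3-methylbut-2-enoyl chloride; 6 formaldehyde
Product: 26 {[(3-methylbut-2-enoyl)oxy]methyl}triphenylphosphonium chloride, via chloromethyl 3-methylbut-2-enoate 25 (not isolated)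
Conditions: 6 (as paraformaldehyde), ZnCl2 (2 mol %), neat, 70 °C; then PPh3, PhMe, 80 °C
Reagents that add atoms: triphenylphosphine c1ccc(cc1)P(c1ccccc1)c1ccccc1
Why: Lewis-acid-catalysed insertion of formaldehyde into the acyl chloride gives the chloromethyl ester, which quaternises PPh3 (SN2) to the Anders–Gaßner acyloxymethyl phosphonium salt.

**Step 13**
Reactants: 23 keto aldehyde; 26 {[(3-methylbut-2-enoyl)oxy]methyl}triphenylphosphonium chloride
Product: 28 target CNP0237201.2, (2S,3R,5S,10S,11S,14R) with (E)-enol 3-methylbut-2-enoate, via acyloxymethylene ylide 27 (not isolated)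
Conditions: 26 (1.5 equiv), NaN(SiMe3)2 (1.4 equiv), THF, −78 °C; then 23, −78 to 0 °C
Reagents that add atoms: none
Why: Wittig olefination (Anders–Gaßner variant) with the acyloxymethylene ylide is selective for the aldehyde over the two ketones and gives the enol ester, with the E isomer expected as the major product and separated from the minor Z isomer by chromatography.

**Compound list**
1 | 3-methylcyclohex-2-en-1-one | CC1=CC(=O)CCC1 | starting material
2 | 5-bromo-2-methylpent-2-ene | CC(C)=CCCBr | starting material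
3 | (4-methylpent-3-en-1-yl)magnesium bromide | CC(C)=CCC[Mg]Br | intermediate
4 | (R)-3-methyl-3-(4-methylpent-3-en-1-yl)cyclohexan-1-one | O=C1CCC[C@](C)(CCC=C(C)C)C1 | intermediate
5 | (S)-5-methyl-5-(4-methylpent-3-en-1-yl)cyclohex-2-en-1-one | O=C1C=CC[C@](C)(CCC=C(C)C)C1 | intermediate
6 | formaldehyde | C=O | starting material
7 | (S)-2-(hydroxymethyl)-5-methyl-5-(4-methylpent-3-en-1-yl)cyclohex-2-en-1-one | O=C1C(CO)=CC[C@](C)(CCC=C(C)C)C1 | intermediate
8 | (5S)-5-(3-bromo-4-hydroxy-4-methylpentyl)-2-(hydroxymethyl)-5-methylcyclohex-2-en-1-one, both CHBr epimers | O=C1C(CO)=CC[C@](C)(CCC(Br)C(C)(C)O)C1 | intermediate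
9 | (1S,2R,5S,8R)-2-hydroperoxy-2-(hydroxymethyl)-8-(2-hydroxypropan-2-yl)-5-methylbicyclo[3.3.1]nonan-3-one | O=C1[C@](OO)(CO)[C@H]2C[C@](C)(CC[C@H]2C(C)(C)O)C1 | intermediate
10 | (1S,2R,5S,8R)-2-hydroxy-2-(hydroxymethyl)-8-(2-hydroxypropan-2-yl)-5-methylbicyclo[3.3.1]nonan-3-one | O=C1[C@](O)(CO)[C@H]2C[C@](C)(CC[C@H]2C(C)(C)O)C1 | intermediate
11 | (2S,3R,11S,14R) C5-nor tricyclic ketol: bicyclo[3.3.1]nonan-3-one with cis-fused 2,2-dimethyltetrahydropyran (C15–O–C18), C3–OH exo | O=C1[C@]2(O)COC(C)(C)[C@@H]3CC[C@@](C)(C[C@@H]32)C1 | intermediate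
12 | bis-silyl derivative of 11: C4(OSiMe3)=C10 enol ether, C3–OSiMe3 | C[Si](C)(C)OC1[C@]2(O[Si](C)(C)C)COC(C)(C)[C@@H]3CC[C@@](C)(C[C@@H]32)C=1 | intermediate
13 | bromoform | BrC(Br)Br | starting material
14 | exo-dibromocyclopropane across C4–C10 of 12 (C5 = CBr2) | C[Si](C)(C)O[C@]12[C@]3(O[Si](C)(C)C)COC(C)(C)[C@@H]4CC[C@@](C)(C[C@@H]43)[C@H]1C2(Br)Br | intermediate
15 | (2S,3R,11S,14R)-5-bromo-3-(trimethylsilyloxy) tricyclic C5(10)-en-4-one (bicyclo[4.3.1]decenone with the pyran of 11) | BrC1C(=O)[C@]2(O[Si](C)(C)C)COC(C)(C)[C@@H]3CC[C@@](C)(C[C@@H]32)C=1 | intermediate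
16 | (2-methylallyl)magnesium chloride | CC(=C)C[Mg]Cl | starting material
17 | tributyl(2-methylallyl)stannane | CCCC[Sn](CCCC)(CCCC)CC(C)=C | intermediate
18 | (2S,3R,11S,14R)-5-(2-methylallyl)-3-(trimethylsilyloxy) tricyclic C5(10)-en-4-one | C=C(C)CC1C(=O)[C@]2(O[Si](C)(C)C)COC(C)(C)[C@@H]3CC[C@@](C)(C[C@@H]32)C=1 | intermediate
19 | vinylmagnesium bromide | C=C[Mg]Br | starting material
20 | C4(OSiMe3)=C5 silyl enol ether of the conjugate adduct, C10-vinyl exo, C3–OSiMe3 | C=C(C)CC1=C(O[Si](C)(C)C)[C@]2(O[Si](C)(C)C)COC(C)(C)[C@@H]3CC[C@@](C)(C[C@@H]32)[C@H]1C=C | intermediate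
21 | (2S,3R,5S,10S,11S,14R)-3-hydroxy-5-(2-methylallyl)-10-vinyl tricyclic 4-ketone | C=C(C)C[C@@H]1C(=O)[C@]2(O)COC(C)(C)[C@@H]3CC[C@@](C)(C[C@@H]32)[C@H]1C=C | intermediate
22 | bis-ozonide of 21 (two 1,2,4-trioxolanes, diastereomer mixture at the ozonide carbons) | CC1(OCOO1)C[C@@H]2C(=O)[C@]3(O)COC(C)(C)[C@@H]4CC[C@@](C)(C[C@@H]43)[C@H]2C5OCOO5 | intermediate
23 | (2S,3R,5S,10S,11S,14R)-3-hydroxy-4-oxo-5-(2-oxopropyl) tricyclic 10-carbaldehyde | CC(=O)C[C@@H]1C(=O)[C@]2(O)COC(C)(C)[C@@H]3CC[C@@](C)(C[C@@H]32)[C@H]1C=O | intermediate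
24 | 3-methylbut-2-enoyl chloride | CC(C)=CC(=O)Cl | starting material
25 | chloromethyl 3-methylbut-2-enoate | CC(C)=CC(=O)OCCl | intermediate
26 | {[(3-methylbut-2-enoyl)oxy]methyl}triphenylphosphonium chloride | CC(C)=CC(=O)OC[P+](c1ccccc1)(c1ccccc1)c1ccccc1.[Cl-] | intermediate
27 | [(3-methylbut-2-enoyl)oxy]methylene(triphenyl)phosphorane | CC(C)=CC(=O)OC=P(c1ccccc1)(c1ccccc1)c1ccccc1 | intermediate
28 | CNP0237201.2: (2S,3R,5S,10S,11S,14R) tricyclic ketol with 5-(2-oxopropyl) and 10-[(E)-2-(3-methylbut-2-enoyloxy)vinyl] | CC(=O)C[C@@H]1C(=O)[C@]2(O)COC(C)(C)[C@@H]3CC[C@@](C)(C[C@@H]32)[C@H]1/C=C/OC(=O)C=C(C)C | target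

**Step count**
Total: 13 steps. Longest linear sequence: 12 steps (steps 1–11, then 13); step 12 is a one-step branch.

**Three steps most likely to fail**

Step 5 (cyclisation–oxygenation). The C14 radical may be oxygenated or reduced before it cyclises, or the C3 radical may be reduced instead of oxygenated. The fallback sets out from 8 and returns at 11, and moves the oxygen introduction to enolate chemistry. Compound 8 is cyclised under strictly anaerobic conditions (Bu3SnH, AIBN, PhH, 80 °C) to (1S,2S,5S,8R)-2-(hydroxymethyl)-8-(2-hydroxypropan-2-yl)-5-methylbicyclo[3.3.1]nonan-3-one F1. Catalytic TsOH in warm benzene then closes the pyran, either by loss of water to the exo-methylene ketone and 6-endo oxa-Michael addition of the tertiary alcohol or by direct ionisation at C15 (both give the same ether), giving the C5-nor tricyclic ketone lacking the C3 hydroxyl F2. Thermodynamic enolisation toward the ring-fusion carbon and oxidation on the exo face (KOt-Bu, O2, P(OEt)3, THF/t-BuOH, −20 °C) gives 11.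

Step 10 (vinyl addition to a hindered 2-substituted enone and C5 protonation). The cuprate may not add next to the quaternary centre. The fallback sets out from 18 and returns at 23, and replaces the organocopper addition by a radical one. Irradiation (390 nm) of 18 in MeCN/1,3-dioxolane with (Bu4N)4W10O32 generates the 1,3-dioxolan-2-yl radical, a masked formyl group that adds to C10 on the exo face. Hydrogen is returned to C5 on the exo face, giving the 10-(1,3-dioxolan-2-yl)-5-(2-methylallyl)-3-(trimethylsilyloxy) tricyclic 4-ketone F3. Ozonolysis (O3, CH2Cl2, −78 °C; Me2S) converts the 2-methylallyl group to acetonyl, giving the 10-(1,3-dioxolan-2-yl)-5-(2-oxopropyl)-3-(trimethylsilyloxy) tricyclic 4-ketone F4. Aqueous HCl/THF removes the acetal and the silyl ether to give 23.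

Step 13 (Wittig). The E/Z ratio may be poor, or the base may trigger aldol chemistry of the keto aldehyde. The fallback sets out from 23 and returns at 28, and fixes the alkene geometry before the C–O bond is made. Takai olefination (CHI3, CrCl2, THF, 0 °C) gives the 10-[(E)-2-iodovinyl] tricyclic diketone F5. Ullmann-type C–O coupling with 3-methylbut-2-enoic acid (CuI, 3,4,7,8-tetramethyl-1,10-phenanthroline, Cs2CO3, PhMe, 70 °C) then gives 28 with retention of the E geometry. The closest precedents for this coupling are copper-mediated couplings of vinyl iodides with amides and the known transfer of carboxylate from monovalent copper carboxylates to vinyl iodides.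

**Further compounds**
F1 | step 5 | (1S,2S,5S,8R)-2-(hydroxymethyl)-8-(2-hydroxypropan-2-yl)-5-methylbicyclo[3.3.1]nonan-3-one | O=C1[C@H](CO)[C@H]2C[C@](C)(CC[C@H]2C(C)(C)O)C1
F2 | step 5 | C5-nor tricyclic ketone lacking the C3 hydroxyl (cis-fused pyran, C3–H exo) | O=C1[C@@H]2COC(C)(C)[C@@H]3CC[C@@](C)(C[C@@H]32)C1
F3 | step 10 | 10-(1,3-dioxolan-2-yl)-5-(2-methylallyl)-3-(trimethylsilyloxy) tricyclic 4-ketone | C=C(C)C[C@@H]1C(=O)[C@]2(O[Si](C)(C)C)COC(C)(C)[C@@H]3CC[C@@](C)(C[C@@H]32)[C@H]1C1OCCO1
F4 | step 10 | 10-(1,3-dioxolan-2-yl)-5-(2-oxopropyl)-3-(trimethylsilyloxy) tricyclic 4-ketone | CC(=O)C[C@@H]1C(=O)[C@]2(O[Si](C)(C)C)COC(C)(C)[C@@H]3CC[C@@](C)(C[C@@H]32)[C@H]1C1OCCO1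
F5 | step 13 | 3-hydroxy-10-[(E)-2-iodovinyl]-5-(2-oxopropyl) tricyclic 4-ketone | CC(=O)C[C@@H]1C(=O)[C@]2(O)COC(C)(C)[C@@H]3CC[C@@](C)(C[C@@H]32)[C@H]1/C=C/I
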